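**Plan**
- Retrosynthesis: the hydroquinone is taken back through its quinone and its 4-methoxyphenol to a benzannulation that cuts three ring C–C bonds (C1–C2, C3–C4, C1–C6). This leaves the terminal alkyne of a 1,4-enyne diketone, one CO and an (E)-propenyl(methoxy)carbene on chromium.
- What allows this is the arene itself: C1 carries OH between C2 (benzylic CH2 of the chain) and C6 (CH3), C4 carries the para oxygen, and C3 and C5 are CH. These six atoms are CO, the two alkyne carbons, the carbene carbon and the two propenyl carbons.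
- The enyne diketone is cut at CH2–C≡CH (allylic bromide plus ethynyl Grignard), at C(CH3)=CH (methylalumination of a terminal alkyne, then CH2O), at CH(OH)–CH2 (propargylation of a lactol) and at the prenyl carbinol (allylation, cross-metathesis).
- Forward: one Weiss–Cook condensation makes both five-membered rings, one ketone is removed, one ring is opened at C2–C3 by ozonolysis of its silyl enol ether, the two chains grow from the resulting lactone, and the benzene ring closes last.
- Stereochemistry: the cis ring fusion fixes the two quaternary carbons relative to each other, and a chiral lithium amide picks one enantiotopic CH2 of the meso ketone and so sets both absolutely. The E alkene comes from syn carboalumination; carbinol carbons are carried as epimer mixtures (undefined in the SMILES) and oxidised away in step 17.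

Key step: step 19

Assumption: one enantiomer of the amide is taken to deprotonate ketone 8 in the sense that gives enol ether 10 as drawn; which one does so is not assigned in advance.

**Route**

Step 1
Reactants: 1 butane-2,3-dione; 2 dimethyl 3-oxopentanedioate (2 equiv)
Product: 3 tetramethyl cis-1,5-dimethyl-3,7-dioxobicyclo[3.3.0]octane-2,4,6,8-tetracarboxylate (present largely as its bis-enol)
Conditions: aq NaHCO3 (pH about 8), rt
Reagents that add atoms: none
Why: Weiss–Cook condensation, in which two aldol/Michael sequences between the 1,2-diketone and two 3-oxoglutarate units close both five-membered rings, and the cis fusion (the only unstrained one for a diquinane) places the two methyl-bearing quaternary carbons cis.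

Step 2
Reactants: 3 tetraester
Product: 4 cis-1,5-dimethylbicyclo[3.3.0]octane-3,7-dione
Conditions: 1 M HCl, AcOH, reflux
Reagents that add atoms: none
Why: Acid hydrolysis of the four β-keto esters followed by decarboxylation is the standard finish of the Weiss–Cook sequence, and the quaternary carbons cannot epimerise.

Step 3
Reactants: 4 dione
Product: 5 cis-1,5-dimethylbicyclo[3.3.0]octane-3,7-dione mono(2,2-dimethylpropane-1,3-diyl) ketal
Conditions: 2,2-dimethylpropane-1,3-diol (1 equiv), TsOH (cat.), toluene, reflux, water separator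
Reagents that add atoms: 2,2-dimethylpropane-1,3-diol, OCC(C)(C)CO
Why: Acid-catalysed ketalisation with one equivalent of diol under water removal should give the mono-ketal statistically, which is separated while bis-ketal and dione are recycled.

Step 4
Reactants: 5 mono-ketal
Product: 7 cis-1,5-dimethylbicyclo[3.3.0]octan-3-one 2,2-dimethylpropane-1,3-diyl ketal, via hydrazone 6 (not isolated)
Conditions: N2H4·H2O, KOH, diethylene glycol, 130 then 200 °C
Reagents that add atoms: none
Why: Wolff–Kishner reduction, in which the hydrazone formed in the flask loses N2 under hot KOH to leave CH2 while the base-stable ketal survives.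

Step 5
Reactants: 7 ketal
Product: 8 cis-1,5-dimethylbicyclo[3.3.0]octan-3-one (meso)
Conditions: 2 M HCl, THF, rt
Reagents that add atoms: water, O
Why: Acid-catalysed ketal hydrolysis returns the remaining ketone in a meso compound whose mirror plane passes through C3 and C7.

Step 6
Reactants: 8 meso ketone
Product: 10 (1S,5R)-1,5-dimethyl-3-(trimethylsilyloxy)bicyclo[3.3.0]oct-2-ene, via lithium enolate 9 (not isolated)
Conditions: C2-symmetric [PhCH(CH3)]2NLi (from the amine and n-BuLi) as the single enantiomer that gives 10, Me3SiCl (present from the start), LiCl, THF, –100 °C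
Reagents that add atoms: chlorotrimethylsilane, C[Si](C)(C)Cl
Why: Enantioselective deprotonation of a meso ketone by a C2-symmetric chiral lithium amide under in situ silyl quench distinguishes the enantiotopic C2 and C4 methylenes and traps the enolate before it can equilibrate, which sets the absolute configuration of both quaternary carbons at once.

Step 7
Reactants: 10 silyl enol ether
Product: 13 2-[(1R,2R)-2-formyl-1,2-dimethylcyclopentyl]acetic acid, via silyloxy ozonide 11 (not isolated), via trimethylsilyl ester 12 (not isolated)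
Conditions: O3, CH2Cl2, –78 °C; Me2S, –78 °C to rt; aqueous work-up
Reagents that add atoms: ozone, [O-][O+]=O
Why: Ozonolysis of a silyl enol ether cleaves C2=C3, so C2 becomes the aldehyde on one quaternary carbon and C3 the acid (first its silyl ester) on the CH2 arm of the other, turning the desymmetrisation into two differentiated arms without touching either stereocentre.

Step 8
Reactants: 13 aldehyde acid; 14 allylmagnesium bromide
Product: 16 (1R,6R)-2-allyl-1,6-dimethyl-3-oxabicyclo[4.3.0]nonan-4-one (both C2 epimers), via hydroxy acid 15 (not isolated)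
Conditions: CH2=CHCH2MgBr (2.5 equiv), THF, –78 to 0 °C; 1 M HCl; TsOH (cat.), CH2Cl2, rt
Reagents that add atoms: none
Why: Grignard addition in which one equivalent deprotonates the acid and the next adds to the neopentyl aldehyde, after which the cis δ-hydroxy acid closes to the six-membered lactone on acidification; the new carbinol carbon is unselective by design and is erased in step 17.

Step 9
Reactants: 16 allyl lactone; 17 2-methylbut-2-ene
Product: 18 (1R,6R)-1,6-dimethyl-2-(3-methylbut-2-enyl)-3-oxabicyclo[4.3.0]nonan-4-one (both C2 epimers)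
Conditions: second-generation Grubbs catalyst (H2IMes)(PCy3)Cl2Ru=CHPh (5 mol %), 2-methylbut-2-ene/CH2Cl2, 40 °C, sealed tube
Reagents that add atoms: none
Why: Olefin cross-metathesis of a terminal alkene with 2-methylbut-2-ene is the standard allyl-to-prenyl conversion and avoids the γ-selectivity of prenyl organometallics, the lactone being inert.

Step 10
Reactants: 18 prenyl lactone
Product: 19 (1R,6R)-1,6-dimethyl-2-(3-methylbut-2-enyl)-3-oxabicyclo[4.3.0]nonan-4-ol (lactol; epimers at C2 and C4)
Conditions: i-Bu2AlH (1.1 equiv), CH2Cl2, –78 °C; aq KNaC4H4O6 (potassium sodium tartrate)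
Reagents that add atoms: none
Why: Partial reduction of a lactone by i-Bu2AlH at low temperature stops at the tetrahedral aluminate, which gives the lactol on work-up.

Step 11
Reactants: 19 lactol; 20 3-bromoprop-1-yne
Product: 21 1-[(1R,2R)-2-(2-hydroxypent-4-ynyl)-1,2-dimethylcyclopentyl]-4-methylpent-3-en-1-ol (epimers at both carbinol carbons)
Conditions: Zn dust, THF/sat. aq NH4Cl, 0 °C to rt
Reagents that add atoms: none
Why: Zinc Barbier propargylation, in which the lactol is in equilibrium with its hydroxy aldehyde and the allenylzinc species formed from 20 adds by SE2' to give the homopropargylic alcohol; the new carbinol carbon is again removed in step 17.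

Step 12
Reactants: 21 diol
Product: 22 (1R,2R)-1-[1-(tert-butyldimethylsilyloxy)-4-methylpent-3-enyl]-2-[2-(tert-butyldimethylsilyloxy)pent-4-ynyl]-1,2-dimethylcyclopentane (TBS = tert-butyldimethylsilyl)
Conditions: TBSOTf (3 equiv), 2,6-lutidine, CH2Cl2, –78 to 0 °C
Reagents that add atoms: tert-butyldimethylsilyl trifluoromethanesulfonate, CC(C)(C)[Si](C)(C)OS(=O)(=O)C(F)(F)F
Why: Silylation with the silyl triflate and 2,6-lutidine covers both secondary alcohols, including the hindered neopentyl one, against the organoaluminium, organolithium and Grignard reagents that follow.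

Step 13
Reactants: 22 bis-silyl ether alkyne
Product: 25 (1R,2R)-1-[1-(TBSO)-4-methylpent-3-enyl]-2-[(E)-2-(TBSO)-6-hydroxy-4-methylhex-4-enyl]-1,2-dimethylcyclopentane, via alkenyldimethylalane 23 (not isolated), via lithium butylalanate 24 (not isolated)
Conditions: AlMe3 (3 equiv), Cp2ZrCl2 (0.5 equiv), CH2Cl2, 0 °C to rt; volatiles removed; n-BuLi, THF, –78 °C; (CH2O)n, –78 °C to rt
Reagents that add atoms: trimethylaluminium, C[Al](C)C; formaldehyde (from paraformaldehyde), C=O
Why: Zirconium-catalysed methylalumination of a terminal alkyne (Negishi carboalumination) adds CH3 and Al syn with Al on the terminal carbon, which fixes the E trisubstituted alkene, and the alkenylalanate made with n-BuLi attacks formaldehyde with retention while the trisubstituted prenyl alkene stays inert.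

Step 14
Reactants: 25 allylic alcohol
Product: 26 (1R,2R)-2-[(E)-6-bromo-2-(TBSO)-4-methylhex-4-enyl]-1-[1-(TBSO)-4-methylpent-3-enyl]-1,2-dimethylcyclopentane
Conditions: CBr4, PPh3, CH2Cl2, 0 °C; used at once
Reagents that add atoms: tetrabromomethane, BrC(Br)(Br)Br
Why: Appel bromination of a primary allylic alcohol runs under neutral conditions, so silyl ethers and both alkenes are spectators.

Step 15
Reactants: 26 allylic bromide; 27 ethynylmagnesium bromide
Product: 28 (1R,2R)-1-[1-(TBSO)-4-methylpent-3-enyl]-2-[(E)-2-(TBSO)-4-methyloct-4-en-7-ynyl]-1,2-dimethylcyclopentane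
Conditions: HC≡CMgBr (3 equiv), CuCl (10 mol %), THF, 0 to 50 °C
Reagents that add atoms: none
Why: Copper-catalysed SN2 coupling of a primary allylic bromide with an alkynyl Grignard reagent is the usual entry to skipped enynes of prenyl type, and attack at the unhindered CH2 keeps the alkene position and its E geometry.

Step 16
Reactants: 28 bis-silyl ether enyne
Product: 29 1-[(1R,2R)-2-[(E)-2-hydroxy-4-methyloct-4-en-7-ynyl]-1,2-dimethylcyclopentyl]-4-methylpent-3-en-1-ol (epimers at both carbinol carbons)
Conditions: HF·pyridine, pyridine, THF, 0 °C to rt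
Reagents that add atoms: none
Why: Fluoride cleavage of both silyl ethers under buffered, weakly acidic conditions keeps base away from the doubly activated CH2 of the 1,4-enyne.

Step 17
Reactants: 29 enyne diol
Product: 30 1-[(1R,2R)-1,2-dimethyl-2-[(E)-4-methyl-2-oxooct-4-en-7-ynyl]cyclopentyl]-4-methylpent-3-en-1-one
Conditions: Dess–Martin periodinane (3 equiv), NaHCO3, CH2Cl2, 0 °C to rt
Reagents that add atoms: none
Why: Dess–Martin oxidation of both secondary alcohols under buffered neutral conditions should give the two β,γ-unsaturated ketones without moving the double bonds into conjugation, erases the stray carbinol centres, and unveils the aldol-prone 1,5-diketone only after the last basic step.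

Step 18
Reactants: 31 (E)-1-bromoprop-1-ene; 32 hexacarbonylchromium Cr(CO)6
Product: 35 pentacarbonyl[(E)-1-methoxybut-2-enylidene]chromium, via (E)-prop-1-enyllithium 33 (not isolated), via lithium acylchromate 34 (not isolated)
Conditions: t-BuLi (2 equiv), Et2O, –78 °C; Cr(CO)6, Et2O, –78 °C to rt; Me3OBF4, CH2Cl2, 0 °C
Reagents that add atoms: trimethyloxonium tetrafluoroborate, C[O+](C)C.F[B-](F)(F)F
Why: Fischer carbene synthesis, in which bromine–lithium exchange with retention gives (E)-propenyllithium, this adds to a CO ligand of Cr(CO)6, and O-methylation of the acylchromate by the oxonium salt gives the alkenyl(methoxy)carbene complex.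

Step 19
Reactants: 30 enyne diketone; 35 pentacarbonyl[(E)-1-methoxybut-2-enylidene]chromium
Product: 37 1-[(1R,2R)-2-[(E)-6-(2-hydroxy-5-methoxy-3-methylphenyl)-4-methyl-2-oxohex-4-enyl]-1,2-dimethylcyclopentyl]-4-methylpent-3-en-1-one, via tricarbonylchromium arene complex 36 (not isolated)
Conditions: 35 (1.5 equiv), THF (0.05 M, degassed), 50 °C, Ar; then air, Et2O, rt
Reagents that add atoms: none
Why: Thermal loss of one CO from 35 frees a site on zerovalent chromium for the terminal alkyne of 30, which inserts with its unsubstituted carbon bonding to the carbene carbon because H is much smaller than the allylic CH2 chain; CO insertion then gives a dienylketene complex. A 6π-electrocyclisation joins the ketene carbon to the propenyl β-carbon and so closes the six-membered carbocycle (three new ring C–C bonds in all), and tautomerisation gives the phenol as its Cr(CO)3 complex 36, which air sets free. This is the Dötz benzannulation of an alkenyl(alkoxy)carbene complex with a terminal alkyne, a reaction known for skipped enynes as well. No stereocentre is formed, and the two quaternary carbons and the E alkene are remote spectators. The step needs regioselectivity (chain ortho to OH, CH3 on the other ortho carbon, OCH3 para), which the steric bias of the terminal alkyne secures, and chemoselectivity for the alkyne over two trisubstituted alkenes and two ketones, which the neutral conditions and the inertness of unactivated alkenes toward the carbene should secure.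

Step 20
Reactants: 37 4-methoxyphenol
Product: 38 2-[(E)-6-[(1R,2R)-1,2-dimethyl-2-(4-methylpent-3-enoyl)cyclopentyl]-3-methyl-5-oxohex-2-enyl]-6-methylcyclohexa-2,5-diene-1,4-dione
Conditions: (NH4)2Ce(NO3)6 (2.2 equiv), MeCN/H2O, 0 °C, short reaction time
Reagents that add atoms: water, O
Why: Oxidative demethylation of a 4-methoxyphenol by tetravalent cerium proceeds by two one-electron oxidations and ipso attack of water at C4, releasing methanol and giving the 1,4-benzoquinone while isolated alkenes and ketones are left alone at 0 °C.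

Step 21
Reactants: 38 quinone
Product: 39 1-[(1R,2R)-2-[(E)-6-(2,5-dihydroxy-3-methylphenyl)-4-methyl-2-oxohex-4-enyl]-1,2-dimethylcyclopentyl]-4-methylpent-3-en-1-one (CNP0294415.1)
Conditions: Na2S2O4, EtOAc/H2O, rt, Ar
Reagents that add atoms: none
Why: Two-electron reduction of the quinone by dithionite in a two-phase system should give the hydroquinone without touching ketones or alkenes, and the product is handled under argon.

**Compound list**

1 | butane-2,3-dione | CC(=O)C(C)=O | starting material
2 | dimethyl 3-oxopentanedioate | COC(=O)CC(=O)CC(=O)OC | starting material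
3 | tetramethyl cis-1,5-dimethyl-3,7-dioxobicyclo[3.3.0]octane-2,4,6,8-tetracarboxylate (keto form drawn; ester-bearing carbons undefined) | O=C1C(C(=O)OC)[C@]2(C)C(C(=O)OC)C(=O)C(C(=O)OC)[C@]2(C)C1C(=O)OC | intermediate
4 | cis-1,5-dimethylbicyclo[3.3.0]octane-3,7-dione | O=C1C[C@]2(C)CC(=O)C[C@]2(C)C1 | intermediate
5 | mono(2,2-dimethylpropane-1,3-diyl) ketal of 4 | O=C1C[C@]2(C)CC3(OCC(C)(C)CO3)C[C@]2(C)C1 | intermediate
6 | hydrazone of 5 (not isolated) | NN=C1C[C@]2(C)CC3(OCC(C)(C)CO3)C[C@]2(C)C1 | intermediate
7 | cis-1,5-dimethylbicyclo[3.3.0]octan-3-one 2,2-dimethylpropane-1,3-diyl ketal | C1C[C@]2(C)CC3(OCC(C)(C)CO3)C[C@]2(C)C1 | intermediate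
8 | cis-1,5-dimethylbicyclo[3.3.0]octan-3-one (meso) | O=C1C[C@]2(C)CCC[C@]2(C)C1 | intermediate
9 | lithium (1S,5R)-1,5-dimethylbicyclo[3.3.0]oct-2-en-3-olate (not isolated) | [Li]OC1=C[C@]2(C)CCC[C@]2(C)C1 | intermediate
10 | (1S,5R)-1,5-dimethyl-3-(trimethylsilyloxy)bicyclo[3.3.0]oct-2-ene | C[Si](C)(C)OC1=C[C@]2(C)CCC[C@]2(C)C1 | intermediate
11 | silyloxy ozonide of 10 (1,2,4-trioxolane spanning former C2 and C3; not isolated) | C[Si](C)(C)OC12OC(OO1)[C@]3(C)CCC[C@]3(C)C2 | intermediate
12 | trimethylsilyl 2-[(1R,2R)-2-formyl-1,2-dimethylcyclopentyl]acetate (not isolated) | O=C[C@]1(C)CCC[C@]1(C)CC(=O)O[Si](C)(C)C | intermediate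
13 | 2-[(1R,2R)-2-formyl-1,2-dimethylcyclopentyl]acetic acid | O=C[C@]1(C)CCC[C@]1(C)CC(=O)O | intermediate
14 | allylmagnesium bromide | C=CC[Mg]Br | starting material
15 | 2-[(1R,2R)-2-(1-hydroxybut-3-enyl)-1,2-dimethylcyclopentyl]acetic acid (carbinol epimers; not isolated) | C=CCC(O)[C@]1(C)CCC[C@]1(C)CC(=O)O | intermediate
16 | (1R,6R)-2-allyl-1,6-dimethyl-3-oxabicyclo[4.3.0]nonan-4-one (C2 epimers) | C=CCC1[C@]2(C)CCC[C@]2(C)CC(=O)O1 | intermediate
17 | 2-methylbut-2-ene | CC=C(C)C | starting material
18 | (1R,6R)-1,6-dimethyl-2-(3-methylbut-2-enyl)-3-oxabicyclo[4.3.0]nonan-4-one (C2 epimers) | CC(C)=CCC1[C@]2(C)CCC[C@]2(C)CC(=O)O1 | intermediate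
19 | (1R,6R)-1,6-dimethyl-2-(3-methylbut-2-enyl)-3-oxabicyclo[4.3.0]nonan-4-ol (epimers at C2 and C4) | CC(C)=CCC1[C@]2(C)CCC[C@]2(C)CC(O)O1 | intermediate
20 | 3-bromoprop-1-yne | C#CCBr | starting material
21 | 1-[(1R,2R)-2-(2-hydroxypent-4-ynyl)-1,2-dimethylcyclopentyl]-4-methylpent-3-en-1-ol (carbinol epimers) | CC(C)=CCC(O)[C@]1(C)CCC[C@]1(C)CC(O)CC#C | intermediate
22 | bis-TBS ether of 21 | CC(C)=CCC(O[Si](C)(C)C(C)(C)C)[C@]1(C)CCC[C@]1(C)CC(O[Si](C)(C)C(C)(C)C)CC#C | intermediate
23 | (E)-alkenyldimethylalane from 22 (not isolated) | CC(C)=CCC(O[Si](C)(C)C(C)(C)C)[C@]1(C)CCC[C@]1(C)CC(O[Si](C)(C)C(C)(C)C)C/C(C)=C/[Al](C)C | intermediate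
24 | lithium butyl(dimethyl)alkenylalanate from 23 (not isolated) | CC(C)=CCC(O[Si](C)(C)C(C)(C)C)[C@]1(C)CCC[C@]1(C)CC(O[Si](C)(C)C(C)(C)C)C/C(C)=C/[Al-](C)(C)CCCC.[Li+] | intermediate
25 | (E)-allylic alcohol, bis-TBS ether | CC(C)=CCC(O[Si](C)(C)C(C)(C)C)[C@]1(C)CCC[C@]1(C)CC(O[Si](C)(C)C(C)(C)C)C/C(C)=C/CO | intermediate
26 | (E)-allylic bromide, bis-TBS ether | CC(C)=CCC(O[Si](C)(C)C(C)(C)C)[C@]1(C)CCC[C@]1(C)CC(O[Si](C)(C)C(C)(C)C)C/C(C)=C/CBr | intermediate
27 | ethynylmagnesium bromide | C#C[Mg]Br | starting material
28 | (E)-1,4-enyne, bis-TBS ether | CC(C)=CCC(O[Si](C)(C)C(C)(C)C)[C@]1(C)CCC[C@]1(C)CC(O[Si](C)(C)C(C)(C)C)C/C(C)=C/CC#C | intermediate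
29 | 1-[(1R,2R)-2-[(E)-2-hydroxy-4-methyloct-4-en-7-ynyl]-1,2-dimethylcyclopentyl]-4-methylpent-3-en-1-ol (carbinol epimers) | CC(C)=CCC(O)[C@]1(C)CCC[C@]1(C)CC(O)C/C(C)=C/CC#C | intermediate
30 | 1-[(1R,2R)-1,2-dimethyl-2-[(E)-4-methyl-2-oxooct-4-en-7-ynyl]cyclopentyl]-4-methylpent-3-en-1-one | CC(C)=CCC(=O)[C@]1(C)CCC[C@]1(C)CC(=O)C/C(C)=C/CC#C | intermediate
31 | (E)-1-bromoprop-1-ene | C/C=C/Br | starting material
32 | hexacarbonylchromium | O=C=[Cr](=C=O)(=C=O)(=C=O)(=C=O)=C=O | starting material
33 | (E)-prop-1-enyllithium (not isolated) | C/C=C/[Li] | intermediate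
34 | lithium pentacarbonyl[(E)-1-oxidobut-2-enylidene]chromate (not isolated) | C/C=C/C(O[Li])=[Cr](=C=O)(=C=O)(=C=O)(=C=O)=C=O | intermediate
35 | pentacarbonyl[(E)-1-methoxybut-2-enylidene]chromium | C/C=C/C(OC)=[Cr](=C=O)(=C=O)(=C=O)(=C=O)=C=O | intermediate
36 | tricarbonylchromium η6-arene complex of 37 (drawn as arene plus Cr(CO)3 fragment; not isolated) | CC(C)=CCC(=O)[C@]1(C)CCC[C@]1(C)CC(=O)C/C(C)=C/Cc1cc(OC)cc(C)c1O.O=C=[Cr](=C=O)=C=O | intermediate
37 | 1-[(1R,2R)-2-[(E)-6-(2-hydroxy-5-methoxy-3-methylphenyl)-4-methyl-2-oxohex-4-enyl]-1,2-dimethylcyclopentyl]-4-methylpent-3-en-1-one | CC(C)=CCC(=O)[C@]1(C)CCC[C@]1(C)CC(=O)C/C(C)=C/Cc1cc(OC)cc(C)c1O | intermediate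
38 | 2-[(E)-6-[(1R,2R)-1,2-dimethyl-2-(4-methylpent-3-enoyl)cyclopentyl]-3-methyl-5-oxohex-2-enyl]-6-methylcyclohexa-2,5-diene-1,4-dione | CC(C)=CCC(=O)[C@]1(C)CCC[C@]1(C)CC(=O)C/C(C)=C/CC1=CC(=O)C=C(C)C1=O | intermediate
39 | 1-[(1R,2R)-2-[(E)-6-(2,5-dihydroxy-3-methylphenyl)-4-methyl-2-oxohex-4-enyl]-1,2-dimethylcyclopentyl]-4-methylpent-3-en-1-one | CC(C)=CCC(=O)[C@]1(C)CCC[C@]1(C)CC(=O)C/C(C)=C/Cc1cc(O)cc(C)c1O | target

**Step count**

Total steps: 21. Longest linear sequence: 20 (steps 1–17 and 19–21); step 18 is a one-step branch.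

**Steps most likely to fail**

Step 19. The chromium vinylcarbene and vinylketene intermediates may be diverted into non-phenol channels, or the β,γ double bonds may migrate into conjugation during heating or during oxidative removal of chromium. The fallback closes the ring before the ketones exist; it sets out from 28 and returns at 38. Heating 28 with 35 in THF at 50 °C should give the tricarbonylchromium arene complex F1 and, after exposure to air, the bis-silyl ether 4-methoxyphenol F2. Oxidation with (NH4)2Ce(NO3)6 in MeCN/H2O should then give the bis-silyl ether quinone F3, HF·pyridine should free the quinone diol F4, and Dess–Martin periodinane should oxidise both carbinols to give 38.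

Step 6. Discrimination between the two enantiotopic methylene groups may be insufficient, giving material of low enantiomeric purity. The fallback replaces asymmetric induction by resolution; it sets out from 8 and returns at 13. LiN(i-Pr)2 and Me3SiCl should give the racemic silyl enol ether F5, and ozonolysis as in step 7 the racemic aldehyde acid F6. This is crystallised with a single enantiomer of N,N-dimethyl-1-phenylethylamine, a tertiary amine that cannot condense with the aldehyde, to enrich the ammonium salt F7 of the (1R,2R) acid. Acidification returns 13; the amine enantiomer is chosen so that the salt of this acid is the less soluble one.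

Step 11. The lactol may fail to open to its hydroxy aldehyde under Barbier conditions, or allenyl instead of propargyl transfer may occur on the hindered substrate. The fallback exposes a free aldehyde; it sets out from 18 and returns at 22. Opening of the lactone with Me2AlN(OCH3)CH3 (from AlMe3 and CH3ONHCH3·HCl) should give the hydroxy Weinreb amide F8. TBSOTf and 2,6-lutidine give the silyloxy Weinreb amide F9, and i-Bu2AlH at –78 °C the silyloxy aldehyde F10. Zinc and 20 in THF/aq NH4Cl should then give the mono-silylated homopropargylic alcohol F11, and a second silylation gives 22.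

**Further compounds**

F1 | step 19 | tricarbonylchromium η6-arene complex of F2 (drawn as arene plus Cr(CO)3 fragment) | CC(C)=CCC(O[Si](C)(C)C(C)(C)C)[C@]1(C)CCC[C@]1(C)CC(O[Si](C)(C)C(C)(C)C)C/C(C)=C/Cc1cc(OC)cc(C)c1O.O=C=[Cr](=C=O)=C=O
F2 | step 19 | bis-TBS ether 4-methoxyphenol | CC(C)=CCC(O[Si](C)(C)C(C)(C)C)[C@]1(C)CCC[C@]1(C)CC(O[Si](C)(C)C(C)(C)C)C/C(C)=C/Cc1cc(OC)cc(C)c1O
F3 | step 19 | bis-TBS ether quinone | CC(C)=CCC(O[Si](C)(C)C(C)(C)C)[C@]1(C)CCC[C@]1(C)CC(O[Si](C)(C)C(C)(C)C)C/C(C)=C/CC1=CC(=O)C=C(C)C1=O
F4 | step 19 | quinone diol | CC(C)=CCC(O)[C@]1(C)CCC[C@]1(C)CC(O)C/C(C)=C/CC1=CC(=O)C=C(C)C1=O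
F5 | step 6 | racemic cis-1,5-dimethyl-3-(trimethylsilyloxy)bicyclo[3.3.0]oct-2-ene (both enantiomers written) | C[Si](C)(C)OC1=C[C@]2(C)CCC[C@]2(C)C1.C[Si](C)(C)OC1=C[C@@]2(C)CCC[C@@]2(C)C1
F6 | step 6 | racemic 2-(2-formyl-1,2-dimethylcyclopentyl)acetic acid, cis methyls (both enantiomers written) | O=C[C@]1(C)CCC[C@]1(C)CC(=O)O.O=C[C@@]1(C)CCC[C@@]1(C)CC(=O)O
F7 | step 6 | N,N-dimethyl-1-phenylethylammonium 2-[(1R,2R)-2-formyl-1,2-dimethylcyclopentyl]acetate (the structure does not show the hand of the amine) | O=C[C@]1(C)CCC[C@]1(C)CC(=O)[O-].CC([NH+](C)C)c1ccccc1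
F8 | step 11 | hydroxy Weinreb amide from 18 | CC(C)=CCC(O)[C@]1(C)CCC[C@]1(C)CC(=O)N(C)OC
F9 | step 11 | silyloxy Weinreb amide | CC(C)=CCC(O[Si](C)(C)C(C)(C)C)[C@]1(C)CCC[C@]1(C)CC(=O)N(C)OC
F10 | step 11 | silyloxy aldehyde | CC(C)=CCC(O[Si](C)(C)C(C)(C)C)[C@]1(C)CCC[C@]1(C)CC=O
F11 | step 11 | mono-silylated homopropargylic alcohol | CC(C)=CCC(O[Si](C)(C)C(C)(C)C)[C@]1(C)CCC[C@]1(C)CC(O)CC#C
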